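**Plan**

- Retrosynthesis: take Si off the 4'-oxygen and Me off the 6-oxygen, then open ring C at C4a–C4 and O1–C2. This leaves 2,3,5-trimethoxy-1,4-benzoquinone and a 3-(syringyl)prop-2-ynal.
- Enabling feature: on ring A, O1 (on C8a) and the C6 oxygen are para, and C4a is the only ring carbon without oxygen. Ring A is therefore trimethoxy-p-benzoquinone at the hydroquinone level, and its single C–H is the future C4a. Quinone plus ynal is an isomer of the 6-hydroxyflavone, because the quinone takes up the two electrons released when the aldehyde C–H becomes the C4 ketone.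
- Forward: the quinone (two steps from 2,6-dimethoxybenzoquinone) and the ynal (three steps from syringaldehyde) are joined at two electrophilic carbons by a light-driven acyl-radical C–H acylation (C4a–C4). Ring C, the only ring that is made, then closes in the same flask (O1–C2).
- End game: methylation of the 6-OH, then removal of the silyl group from the 4'-oxygen.
- Stereochemistry: none to set; the target is achiral.

Key step: step 6

Remark: the target has no stereocentre, stereogenic axis or configurable double bond, so the "single enantiomer" is the one achiral compound and no step needs stereocontrol.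

**Route**

Step 1
Reactants: 1 2,6-dimethoxy-1,4-benzoquinone
Product: 2 3-bromo-2,6-dimethoxy-1,4-benzoquinone
Conditions: Br2 (1.0 equiv), NaOAc (1.1 equiv), AcOH, 20 °C
Reagents that add atoms: bromine BrBr
Why: Electrophilic bromination by addition–elimination: C3–H is the nucleophilic α-carbon of the vinylogous ester MeO–C2=C3–C4=O, so Br+ attacks there and loss of H+ to acetate restores the quinone, with one equivalent of bromine limiting dibromination.

Step 2
Reactants: 2 3-bromo-2,6-dimethoxy-1,4-benzoquinone
Product: 3 2,3,5-trimethoxy-1,4-benzoquinone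
Conditions: NaOMe (1.05 equiv), MeOH/THF, −20 to 0 °C; AcOH quench
Reagents that add atoms: sodium methoxide C[O-].[Na+]
Why: Vinylic nucleophilic substitution (addition–elimination) on a haloquinone: methoxide adds to the bromine-bearing carbon, which is β to the C1 carbonyl, and bromide leaves, while attack at a methoxy-bearing carbon is degenerate.

Step 3
Reactants: 4 syringaldehyde (4-hydroxy-3,5-dimethoxybenzaldehyde)
Product: 5 3,5-dimethoxy-4-(triisopropylsilyloxy)benzaldehyde
Conditions: TIPSCl, imidazole, DMAP (cat.), DMF, 50 °C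
Reagents that add atoms: triisopropylsilyl chloride CC(C)[Si](Cl)(C(C)C)C(C)C
Why: Imidazole-promoted silylation of the phenol; TIPS is chosen because it has no weak C–H bond for the later quinone-triplet step and resists n-BuLi and K2CO3.

Step 4
Reactants: 5 3,5-dimethoxy-4-(triisopropylsilyloxy)benzaldehyde
Product: 6 [4-(2,2-dibromovinyl)-2,6-dimethoxyphenoxy]triisopropylsilane
Conditions: CBr4 (2 equiv), PPh3 (4 equiv), CH2Cl2, 0 °C
Reagents that add atoms: carbon tetrabromide BrC(Br)(Br)Br
Why: First stage of the Corey–Fuchs sequence, a Wittig-type olefination of the aldehyde by Ph3P=CBr2 formed in the flask.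

Step 5
Reactants: 6 [4-(2,2-dibromovinyl)-2,6-dimethoxyphenoxy]triisopropylsilane
Product: 9 3-[3,5-dimethoxy-4-(triisopropylsilyloxy)phenyl]prop-2-ynal, via lithium acetylide 7 (not isolated), via lithium hemiaminolate 8 (not isolated)
Conditions: n-BuLi (2.1 equiv), THF, −78 °C; DMF (3 equiv), −78 to 0 °C; reverse quench into cold 1 M aq. H3PO4/MTBE
Reagents that add atoms: N,N-dimethylformamide CN(C)C=O (formyl group of 9); n-butyllithium [Li]CCCC (lithium of 7 and 8 only)
Why: Second stage of the Corey–Fuchs sequence (Br/Li exchange, Fritsch–Buttenberg–Wiechell shift, deprotonation) gives acetylide 7, which is formylated by DMF, and the acidic reverse quench collapses 8 while keeping the liberated dimethylamine protonated so that it cannot add to the ynal.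

Step 6
Reactants: 3 2,3,5-trimethoxy-1,4-benzoquinone; 9 3-[3,5-dimethoxy-4-(triisopropylsilyloxy)phenyl]prop-2-ynal
Product: 12 6-hydroxy-5,7,8-trimethoxy-2-[3,5-dimethoxy-4-(triisopropylsilyloxy)phenyl]-4H-chromen-4-one, via acylhydroquinone ynone 10 (not isolated), via diethylamino enaminone 11 (not isolated)
Conditions: 3 (1.0 equiv), 9 (1.3 equiv), degassed PhCF3 (0.3 M), 450 nm LEDs, 20 °C, Ar; then evaporate, EtOH, Et2NH (3 equiv), 40 °C, Ar
Reagents that add atoms: none
Why: Proposed new method: blue light excites only quinone 3, whose triplet abstracts the aldehydic hydrogen of 9; the semiquinone/alkynoyl radical pair (or, in a chain, the nucleophilic alkynoyl σ-radical adding to ground-state 3) forms the C4a–C4 bond at C6 of 3, the only ring carbon bearing hydrogen and the β-carbon of the C4 enone, and tautomerisation gives acylhydroquinone 10, so two electrophilic carbons are joined with the quinone as internal oxidant and no by-product. The closest known reaction is the photo-Friedel–Crafts acylation of 1,4-benzo- and naphthoquinones with aliphatic, aromatic and α,β-unsaturated aldehydes to 2-acylhydroquinones; a 2-ynal donor and a quinone carrying three alkoxy groups go beyond it, and the alkynoyl radical should persist because loss of CO would give an sp-alkynyl radical. Ring C is then closed by the known amine route from o-hydroxyaryl ynones to flavones: Et2NH adds to the ynone to give enaminone 11, and the hydroxyl ortho to the acyl group (the future O1) displaces the amine at the β-carbon, a 6-endo addition–elimination that cannot give the 5-exo aurone. No stereocentre is formed. The step needs C- over O-acylation, hydrogen abstraction from CHO rather than from other C–H bonds, and closure through the right oxygen; these should be secured by the single ring C–H of 3, by the TIPS group (no benzylic or comparably weak C–H), by 450 nm light that 9 and 12 do not absorb, and by the fact that the other position ortho to the acyl group carries OMe.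

Step 7
Reactants: 12 6-hydroxy-5,7,8-trimethoxy-2-[3,5-dimethoxy-4-(triisopropylsilyloxy)phenyl]-4H-chromen-4-one
Product: 13 5,6,7,8-tetramethoxy-2-[3,5-dimethoxy-4-(triisopropylsilyloxy)phenyl]-4H-chromen-4-one
Conditions: MeI (3 equiv), K2CO3 (3 equiv), acetone, reflux
Reagents that add atoms: iodomethane CI
Why: Williamson O-methylation of the only free phenol (6-OH, flanked by two methoxy groups but a routine methylation in polymethoxyflavones), under conditions to which the aryl TIPS ether is stable.

Step 8
Reactants: 13 5,6,7,8-tetramethoxy-2-[3,5-dimethoxy-4-(triisopropylsilyloxy)phenyl]-4H-chromen-4-one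
Product: 14 2-(4-hydroxy-3,5-dimethoxyphenyl)-5,6,7,8-tetramethoxy-4H-chromen-4-one (4'-hydroxy-3',5,5',6,7,8-hexamethoxyflavone)
Conditions: TBAF (1.2 equiv), AcOH (1.2 equiv), THF, 0 °C to rt
Reagents that add atoms: none
Why: Fluoride-mediated desilylation driven by Si–F bond formation, buffered with acetic acid so that the pyranone ring and the six methyl ethers are untouched.

**Compound list**

1 | 2,6-dimethoxy-1,4-benzoquinone | COC1=CC(=O)C=C(OC)C1=O | starting material
2 | 3-bromo-2,6-dimethoxy-1,4-benzoquinone | COC1=CC(=O)C(Br)=C(OC)C1=O | intermediate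
3 | 2,3,5-trimethoxy-1,4-benzoquinone | COC1=CC(=O)C(OC)=C(OC)C1=O | intermediate
4 | syringaldehyde (4-hydroxy-3,5-dimethoxybenzaldehyde) | COc1cc(C=O)cc(OC)c1O | starting material
5 | 3,5-dimethoxy-4-(triisopropylsilyloxy)benzaldehyde | COc1cc(C=O)cc(OC)c1O[Si](C(C)C)(C(C)C)C(C)C | intermediate
6 | [4-(2,2-dibromovinyl)-2,6-dimethoxyphenoxy]triisopropylsilane | COc1cc(C=C(Br)Br)cc(OC)c1O[Si](C(C)C)(C(C)C)C(C)C | intermediate
7 | lithium [3,5-dimethoxy-4-(triisopropylsilyloxy)phenyl]acetylide | [Li]C#Cc1cc(OC)c(O[Si](C(C)C)(C(C)C)C(C)C)c(OC)c1 | intermediate (not isolated)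
8 | lithium 1-(dimethylamino)-3-[3,5-dimethoxy-4-(triisopropylsilyloxy)phenyl]prop-2-yn-1-olate (racemic) | [Li]OC(C#Cc1cc(OC)c(O[Si](C(C)C)(C(C)C)C(C)C)c(OC)c1)N(C)C | intermediate (not isolated)
9 | 3-[3,5-dimethoxy-4-(triisopropylsilyloxy)phenyl]prop-2-ynal | O=CC#Cc1cc(OC)c(O[Si](C(C)C)(C(C)C)C(C)C)c(OC)c1 | intermediate
10 | 1-(2,5-dihydroxy-3,4,6-trimethoxyphenyl)-3-[3,5-dimethoxy-4-(triisopropylsilyloxy)phenyl]prop-2-yn-1-one | COc1c(O)c(C(=O)C#Cc2cc(OC)c(O[Si](C(C)C)(C(C)C)C(C)C)c(OC)c2)c(OC)c(O)c1OC | intermediate (not isolated)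
11 | 3-(diethylamino)-1-(2,5-dihydroxy-3,4,6-trimethoxyphenyl)-3-[3,5-dimethoxy-4-(triisopropylsilyloxy)phenyl]prop-2-en-1-one (E isomer drawn; the push–pull C=C isomerises freely) | CCN(CC)/C(=C/C(=O)c1c(O)c(OC)c(OC)c(O)c1OC)c1cc(OC)c(O[Si](C(C)C)(C(C)C)C(C)C)c(OC)c1 | intermediate (not isolated)
12 | 6-hydroxy-5,7,8-trimethoxy-2-[3,5-dimethoxy-4-(triisopropylsilyloxy)phenyl]-4H-chromen-4-one | COc1cc(-c2cc(=O)c3c(OC)c(O)c(OC)c(OC)c3o2)cc(OC)c1O[Si](C(C)C)(C(C)C)C(C)C | intermediate
13 | 5,6,7,8-tetramethoxy-2-[3,5-dimethoxy-4-(triisopropylsilyloxy)phenyl]-4H-chromen-4-one | COc1cc(-c2cc(=O)c3c(OC)c(OC)c(OC)c(OC)c3o2)cc(OC)c1O[Si](C(C)C)(C(C)C)C(C)C | intermediate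
14 | 2-(4-hydroxy-3,5-dimethoxyphenyl)-5,6,7,8-tetramethoxy-4H-chromen-4-one | COc1cc(-c2cc(=O)c3c(OC)c(OC)c(OC)c(OC)c3o2)cc(OC)c1O | target

**Step count and risks**

Total step count: 8. Longest linear sequence: 6 steps (4 to 14, steps 3–8); the quinone arm (steps 1–2) joins at step 6.

Steps most likely to fail:

1. Step 6 (Proposed new method). What may go wrong: hydrogen-atom transfer from the ynal to the donor-substituted quinone triplet may be too slow; the radical pair may recombine at oxygen to give the hydroquinone ester; the quinone carbonyl may photocycloadd to the alkyne; the trialkoxyaryl ring may quench the triplet by electron transfer. Fallback, by known polar chemistry, setting out from 3 and 9 and coming back at 10: 3 is reduced with aqueous Na2S2O4 to 2,3,5-trimethoxybenzene-1,4-diol F1, which MOMCl/i-Pr2NEt converts into 1,4-bis(methoxymethoxy)-2,3,5-trimethoxybenzene F2. Directed ortho-lithiation (n-BuLi, TMEDA, THF, 0 °C) at the single ring C–H, flanked by OMOM and OMe, gives [2,5-bis(methoxymethoxy)-3,4,6-trimethoxyphenyl]lithium F3. This adds 1,2 to ynal 9 at −78 °C to give, after NH4Cl work-up, the racemic propargylic alcohol 1-[2,5-bis(methoxymethoxy)-3,4,6-trimethoxyphenyl]-3-[3,5-dimethoxy-4-(triisopropylsilyloxy)phenyl]prop-2-yn-1-ol F4. MnO2 in CH2Cl2 should oxidise it to the ynone 1-[2,5-bis(methoxymethoxy)-3,4,6-trimethoxyphenyl]-3-[3,5-dimethoxy-4-(triisopropylsilyloxy)phenyl]prop-2-yn-1-one F5. Removal of both MOM groups with HCl in MeOH/THF gives 10, which is cyclised with Et2NH/EtOH as in the second half of step 6 to 12.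

2. Step 2. What may go wrong: methoxide may degrade the quinone core (attack at a carbonyl, redox side reactions) faster than it displaces bromide. Fallback, forming the C–O bond at the arene level, setting out from 2 and coming back at 3: 2 is reduced with Na2S2O4 to 2-bromo-3,5-dimethoxybenzene-1,4-diol F6 and methylated (Me2SO4, K2CO3, acetone) to 2-bromo-1,3,4,5-tetramethoxybenzene F7. Ullmann-type copper-catalysed methoxylation (NaOMe, CuBr, DMF/MeOH, 110 °C) gives pentamethoxybenzene F8. Oxidative demethylation with ceric ammonium nitrate in MeCN/H2O gives 3; both para-dimethoxy pairs of F8 lead to the same quinone.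

3. Step 5. What may go wrong: liberated dimethylamine may add to the ynal during collapse of the hemiaminolate, or the acetylide may be protonated without formylation. Fallback, hydroxymethylation then oxidation with no amine present, setting out from 6 and coming back at 9: acetylide 7 is generated from 6 as before and trapped with paraformaldehyde to give 3-[3,5-dimethoxy-4-(triisopropylsilyloxy)phenyl]prop-2-yn-1-ol F9, which is isolated and oxidised with MnO2 in CH2Cl2 to 9.

**Further compounds**

F1 | step 6 | 2,3,5-trimethoxybenzene-1,4-diol | COc1cc(O)c(OC)c(OC)c1O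
F2 | step 6 | 1,4-bis(methoxymethoxy)-2,3,5-trimethoxybenzene | COCOc1cc(OC)c(OCOC)c(OC)c1OC
F3 | step 6 | [2,5-bis(methoxymethoxy)-3,4,6-trimethoxyphenyl]lithium | [Li]c1c(OCOC)c(OC)c(OC)c(OCOC)c1OC
F4 | step 6 | 1-[2,5-bis(methoxymethoxy)-3,4,6-trimethoxyphenyl]-3-[3,5-dimethoxy-4-(triisopropylsilyloxy)phenyl]prop-2-yn-1-ol (racemic) | COCOc1c(OC)c(OC)c(OCOC)c(OC)c1C(O)C#Cc1cc(OC)c(O[Si](C(C)C)(C(C)C)C(C)C)c(OC)c1
F5 | step 6 | 1-[2,5-bis(methoxymethoxy)-3,4,6-trimethoxyphenyl]-3-[3,5-dimethoxy-4-(triisopropylsilyloxy)phenyl]prop-2-yn-1-one | COCOc1c(OC)c(OC)c(OCOC)c(OC)c1C(=O)C#Cc1cc(OC)c(O[Si](C(C)C)(C(C)C)C(C)C)c(OC)c1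
F6 | step 2 | 2-bromo-3,5-dimethoxybenzene-1,4-diol | COc1cc(O)c(Br)c(OC)c1O
F7 | step 2 | 2-bromo-1,3,4,5-tetramethoxybenzene | COc1cc(OC)c(Br)c(OC)c1OC
F8 | step 2 | pentamethoxybenzene | COc1cc(OC)c(OC)c(OC)c1OC
F9 | step 5 | 3-[3,5-dimethoxy-4-(triisopropylsilyloxy)phenyl]prop-2-yn-1-ol | OCC#Cc1cc(OC)c(O[Si](C(C)C)(C(C)C)C(C)C)c(OC)c1
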